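## Structural features

The target is a humulane-type sesquiterpenoid ester built on one eleven-membered carbocycle, numbered here C1 (bearing the exocyclic methylene), C2=C3, C4 (gem-dimethyl), C5 (acyloxy carbon), C6, C7, C8(Me)=C9, C10 and C11. The exocyclic methylene and the E C2=C3 bond form a 2-substituted 1,3-diene, and the E trisubstituted C8=C9 bond stands in a 1,5-relationship to C1. C5 is the only stereocentre (R, priorities O > C4 > C6 > H); it is a neopentyl-type secondary carbinol between quaternary C4 and C6, esterified with 4-hydroxy-3-methoxybenzoic acid, so no neighbouring stereocentre can relay its configuration and a reagent has to set it. Fragile groups are the conjugated diene (acid, radicals, metal hydrides), the medium-ring polyene as a whole (transannular cyclisation under strong acid), the aryl ester (strong base, hydride) and the free phenol (oxidation, competing acylation). The real difficulty is to close a strained eleven-membered ring containing two E ring olefins while assembling the congested C3–C4–C5 segment, where a quaternary carbon lies between an sp2 carbon and the stereocentre. The key step exploits the oxygenation pattern of this segment: C4 is α to C5, so with C5 as a ketone it is an enolate carbon, and C3 is β to C1, so with C1 as a masked ketone it can be an aldehyde carbon whose aldol hydroxyl is later expelled toward C2. Because C4 carries no hydrogen, neither the enolate site (once a leaving group marks it) nor the direction of that elimination is open to choice.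

## Logic of the disconnections

26 ⇒ 25. The aryl O–Si bond is cut (retrosynthetically, the phenol is masked). The phenol must be blocked while the acid is activated. The forward step needs a fluoride cleavage mild enough to leave the hindered benzoate untouched.

25 ⇒ 20 + 23. The acyl C–O bond of the ester is cut. This separates the terpenoid from the aromatic part, and 23 goes back to 21 by silylation. The forward acylation has to reach a neopentyl-type alcohol without touching the C5–O bond, so that the configuration is kept.

20 ⇒ 19. The C5–H bond is cut, turning the only stereocentre into a ketone. From here back every compound is achiral or racemic. The forward reduction must be reagent-controlled, distinguishing the quaternary C4 side from the C6 methylene side, and must not hydroborate the diene.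

19 ⇒ 18. The exocyclic C1=CH2 bond is cut to a C1 carbonyl, replacing the sensitive diene by an enone. The forward olefination must choose C1 over the C5 ketone; the quaternary neighbour of C5 is relied on for that.

18 ⇒ 16 (through 17). The C2=C3 π bond is replaced by C3–OH and C2–H, and C1 is re-masked as a dioxolane. This exposes the aldol retron C3(OH)–C4–C5(=O). The forward step needs ketal hydrolysis and loss of water toward C2 only, with E geometry.

16 ⇒ 14. The ring bond C3–C4 is cut. This opens the macrocycle to an acyclic chain with an aldehyde at C3 and a tertiary bromide at C4. The forward step must generate the enolate at C4 only, must not reduce the aldehyde, and must favour ring closure over oligomerisation.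

14 ⇒ 13 ⇒ 12. The C4–Br bond is traced to a tetrasubstituted silyl enol ether and the C3 aldehyde to the methyl ester. A direct bromination of an isopropyl ketone would have to tell C4 from C6 and spare the C8=C9 olefin and the ketal. The enol silane removes that choice, protects the C5 carbonyl during the ester reduction, and makes a hydroxyl protecting group unnecessary. The forward steps require a partial ester reduction and a bromination that touches only the enol ether; 14 is made last and used at once.

12 ⇒ 11. The O–Si bond and one C–H bond of a C4 methyl group are cut, leading to an isopropenyl ketone. The enolate position is then defined by conjugate hydride delivery, not by deprotonation. The forward step needs clean 1,4-hydrosilylation.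

11 ⇒ 8 + 9. The C6–C7 bond is cut between an allylic bromide and the acetyl methyl of 9. The forward step needs kinetic deprotonation of the enone at the methyl group and alkylation faster than Michael addition.

8 ⇒ 7 ⇒ 5. The C7–Br and C7–O bonds are cut back to a methyl group of the prenyl terminus. The forward allylic oxidation must pick the methyl trans to the chain, which fixes the E geometry of C8=C9 for the rest of the route.

5 ⇒ 4 ⇒ 1 + 2. The two ketal C–O bonds and the C10–C11 bond are cut. All eleven ring carbons then come from 1, 2 and 9. The forward alkylation must occur at the terminal carbon of the dianion of 1.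

## Other disconnections considered

Alternative 1: The ring is cut at C1–C2. The precursor would be acyclic enol triflate A1: a 1-alken-2-yl triflate at C1, a vinyl group on C4, and the silyl-protected vanillate already on C5.
- Forward step: zerovalent palladium inserts into the C1–O bond, the alkenyl palladium (divalent) adds across the vinyl group with C1 bonding to C2, and syn β-hydride elimination, possible only from C2, gives the E C2=C3 bond and diene A2, which is identical with 25.
- In favour: ring, diene and olefin geometry arise in one step, and A2 is one desilylation from the target. C5 can be set early in open-chain material, for example by an enantioselective tert-prenylation of an aldehyde that creates C4, C5 and the vinyl group together. On step economy, and in avoiding both a macrocyclic ketone reduction and a site-selective methylenation, this plan is the better one. The new bond also lies one atom further from the quaternary carbon, a steric advantage.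
- Against: the closure is an 11-endo insertion onto a vinyl group attached to a quaternary carbon, slow relative to catalyst decay. The Pd–H released can re-add to the new 1,3-diene or the C8=C9 olefin and move double bonds. The simple alkenyl triflate is prone to elimination to an alkyne under the basic conditions and must be made regioselectively from a methyl ketone in the presence of the aryl ester.
- Comparison: the chosen aldol is driven by strong samarium–oxygen bonding and forms the diene only after ring closure, away from metal hydrides. It is the mechanistically safer ring closure, at the price of more steps.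

Alternative 2: The ring is cut at C7–C8. The precursor would be cyclopropanol A3, in which C5 is the carbinol carbon of the three-membered ring (C6 and C7 its methylenes) and C8 carries an E alkenyl iodide.
- Forward step: zerovalent palladium adds to the C–I bond, the cyclopropanol binds as alkoxide to divalent palladium, β-carbon elimination opens the ring to a β-palladated ketone, and reductive elimination forms C7–C8 with retention of olefin geometry. The product is dienone A4, identical with 19.
- In favour: ring strain is released, and the new bond joins two unhindered carbons far from C4, which is better than bond formation at the quaternary centre. The C5 ketone and C1 methylene are present directly, so the selective Wittig step of the chosen plan is not needed, a point on which this alternative is better. Control of C8=C9 geometry is equal (stereospecific here, set by allylic oxidation in the chosen plan).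
- Against: β-hydride elimination of the β-palladated ketone to an enone is the usual competing path and should gain when reductive elimination must pass through a twelve-membered palladacycle. Macrocyclic versions of this coupling have little precedent. A3 needs the diene, the alkenyl iodide and the cyclopropanol (for example by a Kulinkovich reaction of a hindered ester with EtMgBr and Ti(Oi-Pr)4) assembled in one chain, and the diene must then survive palladium.
- Comparison: both plans converge on the same dienone, so the endgame is equal and the step count to the precursor is not lower. The mechanistic support for the chosen closure is stronger.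

Alternative 3: The ring is cut at C10–C11. The precursor would be dibromide A5 with allylic bromides at C10 and C11, the diene and the C5 silyl ether in place.
- Forward step: Ni(CO)4, a zerovalent nickel reagent, converts both termini into π-allyl nickel units and couples the two primary carbons to give triene A6, the silyl ether of 20.
- In favour: two unhindered primary carbons are joined, sterically easier than the chosen bond. All olefins and the stereocentre are already present, and A6 is three steps from the target, equal to the chosen endgame from 20 plus one desilylation.
- Against: Ni(CO)4 is volatile, extremely toxic and needed in excess, so on safety this plan is clearly worse. The π-allyl nickel intermediates interconvert syn and anti forms, so the E geometry at C8=C9 is not secure, and coupling at the tertiary terminus or between molecules can compete. The 2-(bromomethyl)-1,3-diene end of A5 is a polymerisable electrophile, and A5 must contain the stereocentre next to the quaternary carbon, which costs as many steps as 14.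
- Comparison: the chosen plan fixes the C8=C9 geometry in step 3 and never passes through an allyl–metal species, which is better for geometry. Alternative 3 is equal on post-cyclisation steps and better only in the steric ease of the bond formed.

Key step: step 9

Assumption: 16 and 17 are carried as racemates because their only stereocentre (C3) is destroyed in step 10; solutions of SmI2 and LiN(i-Pr)2 are taken as purchased reagents.

## Route

Step 1
Reactants: 1 methyl acetoacetate (methyl 3-oxobutanoate); 2 prenyl bromide (1-bromo-3-methylbut-2-ene)
Product: 4 methyl 7-methyl-3-oxooct-6-enoate, via acetoacetate dianion 3 (not isolated)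
Conditions: NaH, THF, 0 °C; n-BuLi, 0 °C; then 2, 0 °C → rt; aq. HCl
Reagents that add atoms: none
Why: Alkylation of a β-keto ester dianion: the terminal, more basic carbanion of 3 displaces the allylic bromide (SN2) while the stabilised enolate stays intact, forming the C10–C11 bond.

Step 2
Reactants: 4 methyl 7-methyl-3-oxooct-6-enoate
Product: 5 methyl 2-[2-(4-methylpent-3-en-1-yl)-1,3-dioxolan-2-yl]acetate
Conditions: HOCH2CH2OH, p-TsOH·H2O (cat.), benzene, reflux, Dean–Stark
Reagents that add atoms: ethylene glycol, OCCO
Why: Acid-catalysed ketalisation with azeotropic removal of water, routine for β-keto esters; it masks C1 so that C2 is never a 1,3-dicarbonyl methylene, and the trisubstituted olefin is inert to catalytic sulfonic acid.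

Step 3
Reactants: 5 methyl 2-[2-(4-methylpent-3-en-1-yl)-1,3-dioxolan-2-yl]acetate
Product: 7 methyl 2-{2-[(3E)-5-hydroxy-4-methylpent-3-en-1-yl]-1,3-dioxolan-2-yl}acetate, via over-oxidised enal 6 (not isolated)
Conditions: SeO2 (cat.), t-BuOOH, CH2Cl2, 0 °C → rt; then NaBH4, MeOH, 0 °C
Reagents that add atoms: tert-butyl hydroperoxide, CC(C)(C)OO; selenium dioxide (oxygen carrier), O=[Se]=O
Why: SeO2-catalysed allylic oxidation (ene reaction, then [2,3]-sigmatropic shift) attacks the gem-dimethyl end of the olefin at the methyl trans to the chain, so C7 is oxygenated with E geometry. NaBH4 returns any enal 6 to 7 without reducing the ester.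

Step 4
Reactants: 7 methyl 2-{2-[(3E)-5-hydroxy-4-methylpent-3-en-1-yl]-1,3-dioxolan-2-yl}acetate
Product: 8 methyl 2-{2-[(3E)-5-bromo-4-methylpent-3-en-1-yl]-1,3-dioxolan-2-yl}acetate
Conditions: CBr4, PPh3, CH2Cl2, 0 °C
Reagents that add atoms: carbon tetrabromide, BrC(Br)(Br)Br
Why: Appel bromination: SN2 displacement of the oxyphosphonium at the primary allylic carbon under neutral conditions, so olefin geometry, ketal and ester are kept.

Step 5
Reactants: 8 methyl 2-{2-[(3E)-5-bromo-4-methylpent-3-en-1-yl]-1,3-dioxolan-2-yl}acetate; 9 3-methylbut-3-en-2-one
Product: 11 methyl 2-{2-[(3E)-4,8-dimethyl-7-oxonona-3,8-dien-1-yl]-1,3-dioxolan-2-yl}acetate, via lithium dienolate 10 (not isolated)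
Conditions: LiN(i-Pr)2, THF, −78 °C, slow addition of 9 (3 equiv); then 8, DMPU, −78 → −20 °C
Reagents that add atoms: none
Why: Kinetic deprotonation of the enone at its acetyl methyl gives cross-conjugated dienolate 10, which is alkylated by the primary allylic bromide (enolate SN2 alkylation) to form C6–C7. The isopropenyl group is carried because it later defines the enolate position at C4; the hindered ester beside the ketal carbon is not attacked at these temperatures.

Step 6
Reactants: 11 methyl 2-{2-[(3E)-4,8-dimethyl-7-oxonona-3,8-dien-1-yl]-1,3-dioxolan-2-yl}acetate
Product: 12 methyl 2-{2-[(3E)-4,8-dimethyl-7-(triethylsilyloxy)nona-3,7-dien-1-yl]-1,3-dioxolan-2-yl}acetate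
Conditions: Et3SiH, RhCl(PPh3)3 (1 mol %), benzene, 50 °C
Reagents that add atoms: triethylsilane, CC[SiH](CC)CC
Why: Rhodium-catalysed 1,4-hydrosilylation of an α,β-unsaturated ketone with a monohydrosilane puts hydrogen on the terminal CH2 and silicon on oxygen, so only the tetrasubstituted C4=C5 enol silane can form. The isolated trisubstituted olefin, ester and ketal do not react.

Step 7
Reactants: 12 methyl 2-{2-[(3E)-4,8-dimethyl-7-(triethylsilyloxy)nona-3,7-dien-1-yl]-1,3-dioxolan-2-yl}acetate
Product: 13 2-{2-[(3E)-4,8-dimethyl-7-(triethylsilyloxy)nona-3,7-dien-1-yl]-1,3-dioxolan-2-yl}acetaldehyde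
Conditions: i-Bu2AlH (1.1 equiv), CH2Cl2, −78 °C; MeOH, then aq. potassium sodium tartrate
Reagents that add atoms: none
Why: Partial ester reduction: the aluminium hemiacetal, held by chelation to a ketal oxygen, survives at −78 °C until hydrolytic work-up releases the aldehyde. The enol silane keeps the C5 carbonyl hidden from hydride.

Step 8
Reactants: 13 2-{2-[(3E)-4,8-dimethyl-7-(triethylsilyloxy)nona-3,7-dien-1-yl]-1,3-dioxolan-2-yl}acetaldehyde
Product: 14 2-{2-[(3E)-8-bromo-4,8-dimethyl-7-oxonon-3-en-1-yl]-1,3-dioxolan-2-yl}acetaldehyde
Conditions: NBS (1.05 equiv), NaHCO3, THF, −78 °C; aq. Na2S2O3 work-up, used crude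
Reagents that add atoms: N-bromosuccinimide, O=C1CCC(=O)N1Br
Why: Electrophilic bromination of a silyl enol ether at its nucleophilic carbon C4, which reacts with NBS far faster than the trisubstituted olefin or the aldehyde. The tertiary bromide is thus placed without any regiochemical choice, under neutral conditions that spare the ketal.

Step 9
Reactants: 14 2-{2-[(3E)-8-bromo-4,8-dimethyl-7-oxonon-3-en-1-yl]-1,3-dioxolan-2-yl}acetaldehyde
Product: 16 (12E)-7-hydroxy-8,8,12-trimethyl-1,4-dioxaspiro[4.10]pentadec-12-en-9-one (racemic), via samarium enolate 15 (not isolated)
Conditions: SmI2 (2.5 equiv), THF, −78 °C, slow addition of 14 (final ca. 0.003 M); sat. aq. NH4Cl at −78 °C, then rt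
Reagents that add atoms: none
Why: SmI2, a divalent samarium reagent, transfers two electrons to the tertiary C–Br bond of the α-bromo ketone much faster than to the aldehyde and gives trivalent samarium enolate 15, whose position at C4 (never C6) is dictated by where the bromine sat. The oxophilic metal then binds the aldehyde oxygen and the enolate carbon adds through a cyclic chelated transition state, forming the C3–C4 bond and the quaternary carbon. The closest known reaction type is the SmI2-mediated intramolecular Reformatsky (reductive aldol) cyclisation of α-bromo carbonyl compounds onto aldehydes, which has been used for medium and large rings. The one ring closed is the eleven-membered carbocycle, in an 11-exo-trig mode at the aldehyde carbonyl with the enolate double bond inside the new ring. The one new stereocentre, the C3 carbinol, needs no control because it is removed in step 10. The step needs chemoselective reduction of the bromide over the aldehyde, secured by the low reduction potential of the α-bromo ketone at −78 °C without additives, and cyclisation in preference to oligomerisation, secured by slow addition at high dilution and helped by the E olefin and the gem-dimethyl group, which limit the conformations of the chain. The dioxolane keeps the C2 hydrogens from being acidic enough to quench the enolate, and the samarium aldolate chelate is kept cold until quenching to limit retro-aldol opening.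

Step 10
Reactants: 16 (12E)-7-hydroxy-8,8,12-trimethyl-1,4-dioxaspiro[4.10]pentadec-12-en-9-one (racemic)
Product: 18 (2E,8E)-4,4,8-trimethylcycloundeca-2,8-diene-1,5-dione, via hydroxy diketone 17 (not isolated)
Conditions: p-TsOH·H2O (0.3 equiv), acetone–H2O (20:1), rt → 50 °C
Reagents that add atoms: water, O
Why: Acid hydrolysis of the dioxolane gives 17, whose C1 ketone enolises toward C2 and expels the C3 hydroxyl (aldol dehydration); elimination can only go toward C2 because C4 has no hydrogen. The E enone is the thermodynamic isomer beside the gem-dimethyl carbon, and transannular aldol between the two ketones is blocked because it would enclose an E olefin in a six- or seven-membered ring.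

Step 11
Reactants: 18 (2E,8E)-4,4,8-trimethylcycloundeca-2,8-diene-1,5-dione
Product: 19 (3E,8E)-2,2,9-trimethyl-5-methylidenecycloundeca-3,8-dien-1-one
Conditions: Ph3PCH3Br, KOt-Bu, THF, 0 °C; then 18 (1.1 equiv ylide), −20 → 0 °C
Reagents that add atoms: methyltriphenylphosphonium bromide, C[P+](c1ccccc1)(c1ccccc1)c1ccccc1.[Br-]
Why: Wittig methylenation: the C1 carbonyl, flanked by a CH2 and an sp2 carbon, is much more accessible than the C5 carbonyl next to quaternary C4, so one equivalent of ylide at low temperature should convert C1 only. Conjugate addition is blocked by the neopentyl position of C3.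

Step 12
Reactants: 19 (3E,8E)-2,2,9-trimethyl-5-methylidenecycloundeca-3,8-dien-1-one
Product: 20 (1R,3E,8E)-2,2,9-trimethyl-5-methylidenecycloundeca-3,8-dien-1-ol
Conditions: (S)-2-methyl-CBS-oxazaborolidine (0.2 equiv), catecholborane (1.5 equiv), toluene, −78 → −40 °C; MeOH, aq. NaOH
Reagents that add atoms: none
Why: CBS reduction: the ketone binds to the oxazaborolidine boron with the quaternary C4 side as the large group turned away from the catalyst substituent, and hydride from the coordinated borane reaches the face that gives the R carbinol, the same sense as for tert-alkyl methyl ketones with the (S)-catalyst. Catecholborane is used because it does not hydroborate the diene at this temperature.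

Step 13
Reactants: 21 vanillic acid (4-hydroxy-3-methoxybenzoic acid)
Product: 23 4-(tert-butyldimethylsilyloxy)-3-methoxybenzoic acid, via silyl ester 22 (not isolated)
Conditions: TBSCl (2.3 equiv), imidazole, DMF, rt; then AcOH–THF–H2O (3:1:1), rt
Reagents that add atoms: tert-butyldimethylsilyl chloride, CC(C)(C)[Si](C)(C)Cl
Why: Silylation of both acidic OH groups followed by selective hydrolysis of the much more labile silyl ester leaves the phenol masked, so the acid can be activated without self-condensation.

Step 14
Reactants: 20 (1R,3E,8E)-2,2,9-trimethyl-5-methylidenecycloundeca-3,8-dien-1-ol; 23 4-(tert-butyldimethylsilyloxy)-3-methoxybenzoic acid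
Product: 25 (1R,3E,8E)-2,2,9-trimethyl-5-methylidenecycloundeca-3,8-dien-1-yl 4-(tert-butyldimethylsilyloxy)-3-methoxybenzoate, via mixed anhydride 24 (not isolated)
Conditions: 2,4,6-Cl3C6H2COCl, Et3N, THF, rt; then 20, DMAP, toluene, rt → 60 °C
Reagents that add atoms: none
Why: Yamaguchi esterification: DMAP attacks mixed anhydride 24 at the less hindered aroyl carbonyl and the acylpyridinium acylates the hindered C5 alcohol. The C5–O bond is not broken, so the R configuration is retained.

Step 15
Reactants: 25 (1R,3E,8E)-2,2,9-trimethyl-5-methylidenecycloundeca-3,8-dien-1-yl 4-(tert-butyldimethylsilyloxy)-3-methoxybenzoate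
Product: 26 (1R,3E,8E)-2,2,9-trimethyl-5-methylidenecycloundeca-3,8-dien-1-yl 4-hydroxy-3-methoxybenzoate
Conditions: Bu4NF, AcOH, THF, 0 °C
Reagents that add atoms: none
Why: Fluoride-mediated cleavage of the aryl silyl ether, driven by Si–F bond formation and buffered with acetic acid so that the phenoxide cannot attack the ester; the diene and the stereocentre are not affected.

## Compound list

1 | methyl acetoacetate | COC(=O)CC(C)=O | starting material
2 | prenyl bromide (1-bromo-3-methylbut-2-ene) | CC(C)=CCBr | starting material
3 | sodium lithium dianion of methyl acetoacetate | COC([O-])=CC(=C)[O-].[Na+].[Li+] | intermediate (not isolated)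
4 | methyl 7-methyl-3-oxooct-6-enoate | COC(=O)CC(=O)CCC=C(C)C | intermediate
5 | methyl 2-[2-(4-methylpent-3-en-1-yl)-1,3-dioxolan-2-yl]acetate | COC(=O)CC1(OCCO1)CCC=C(C)C | intermediate
6 | methyl 2-{2-[(3E)-4-methyl-5-oxopent-3-en-1-yl]-1,3-dioxolan-2-yl}acetate | COC(=O)CC1(OCCO1)CC/C=C(\C)C=O | intermediate (not isolated)
7 | methyl 2-{2-[(3E)-5-hydroxy-4-methylpent-3-en-1-yl]-1,3-dioxolan-2-yl}acetate | COC(=O)CC1(OCCO1)CC/C=C(\C)CO | intermediate
8 | methyl 2-{2-[(3E)-5-bromo-4-methylpent-3-en-1-yl]-1,3-dioxolan-2-yl}acetate | COC(=O)CC1(OCCO1)CC/C=C(\C)CBr | intermediate
9 | 3-methylbut-3-en-2-one | CC(=O)C(C)=C | starting material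
10 | lithium 3-methylbuta-1,3-dien-2-olate | C=C([O-])C(C)=C.[Li+] | intermediate (not isolated)
11 | methyl 2-{2-[(3E)-4,8-dimethyl-7-oxonona-3,8-dien-1-yl]-1,3-dioxolan-2-yl}acetate | COC(=O)CC1(OCCO1)CC/C=C(\C)CCC(=O)C(C)=C | intermediate
12 | methyl 2-{2-[(3E)-4,8-dimethyl-7-(triethylsilyloxy)nona-3,7-dien-1-yl]-1,3-dioxolan-2-yl}acetate | COC(=O)CC1(OCCO1)CC/C=C(\C)CCC(O[Si](CC)(CC)CC)=C(C)C | intermediate
13 | 2-{2-[(3E)-4,8-dimethyl-7-(triethylsilyloxy)nona-3,7-dien-1-yl]-1,3-dioxolan-2-yl}acetaldehyde | O=CCC1(OCCO1)CC/C=C(\C)CCC(O[Si](CC)(CC)CC)=C(C)C | intermediate
14 | 2-{2-[(3E)-8-bromo-4,8-dimethyl-7-oxonon-3-en-1-yl]-1,3-dioxolan-2-yl}acetaldehyde | O=CCC1(OCCO1)CC/C=C(\C)CCC(=O)C(C)(C)Br | intermediate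
15 | diiodosamarium enolate of 14 (trivalent samarium, O-bound at C5, C4=C5) | O=CCC1(OCCO1)CC/C=C(\C)CCC(O[Sm](I)I)=C(C)C | intermediate (not isolated)
16 | (12E)-7-hydroxy-8,8,12-trimethyl-1,4-dioxaspiro[4.10]pentadec-12-en-9-one (racemic) | OC1CC2(OCCO2)CC/C=C(\C)CCC(=O)C1(C)C | intermediate
17 | (8E)-3-hydroxy-2,2,9-trimethylcycloundec-8-ene-1,5-dione (racemic) | OC1CC(=O)CC/C=C(\C)CCC(=O)C1(C)C | intermediate (not isolated)
18 | (2E,8E)-4,4,8-trimethylcycloundeca-2,8-diene-1,5-dione | O=C1/C=C/C(C)(C)C(=O)CC/C(C)=C/CC1 | intermediate
19 | (3E,8E)-2,2,9-trimethyl-5-methylidenecycloundeca-3,8-dien-1-one | C=C1/C=C/C(C)(C)C(=O)CC/C(C)=C/CC1 | intermediate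
20 | (1R,3E,8E)-2,2,9-trimethyl-5-methylidenecycloundeca-3,8-dien-1-ol | C=C1/C=C/C(C)(C)[C@H](O)CC/C(C)=C/CC1 | intermediate
21 | vanillic acid | COc1cc(ccc1O)C(O)=O | starting material
22 | tert-butyldimethylsilyl 4-(tert-butyldimethylsilyloxy)-3-methoxybenzoate | COc1cc(ccc1O[Si](C)(C)C(C)(C)C)C(=O)O[Si](C)(C)C(C)(C)C | intermediate (not isolated)
23 | 4-(tert-butyldimethylsilyloxy)-3-methoxybenzoic acid | COc1cc(ccc1O[Si](C)(C)C(C)(C)C)C(O)=O | intermediate
24 | 4-(tert-butyldimethylsilyloxy)-3-methoxybenzoic 2,4,6-trichlorobenzoic anhydride | COc1cc(ccc1O[Si](C)(C)C(C)(C)C)C(=O)OC(=O)c1c(Cl)cc(Cl)cc1Cl | intermediate (not isolated)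
25 | (1R,3E,8E)-2,2,9-trimethyl-5-methylidenecycloundeca-3,8-dien-1-yl 4-(tert-butyldimethylsilyloxy)-3-methoxybenzoate | C=C1/C=C/C(C)(C)[C@H](OC(=O)c2ccc(O[Si](C)(C)C(C)(C)C)c(OC)c2)CC/C(C)=C/CC1 | intermediate
26 | (1R,3E,8E)-2,2,9-trimethyl-5-methylidenecycloundeca-3,8-dien-1-yl 4-hydroxy-3-methoxybenzoate | C=C1/C=C/C(C)(C)[C@H](OC(=O)c2ccc(O)c(OC)c2)CC/C(C)=C/CC1 | target

## Step count and least certain steps

Total: 15 steps. Longest linear sequence: 14 steps (steps 1–12, 14 and 15); step 13 is a one-step side branch.

Step 9 (key step).
- What may go wrong: protonation of the samarium enolate before ring closure (net debromination), intermolecular aldol addition leading to oligomers, retro-aldol opening of the strained aldolate on warming, or β-elimination of a ketal oxygen from the aldehyde.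
- Fallback: set out from 13 and close the same bond as an intramolecular Mukaiyama aldol addition. BF3·OEt2 in CH2Cl2 at −78 °C under high dilution activates the aldehyde, and the neutral enol silane attacks through an open transition state with no basic enolate and no reductant. Hydrolytic work-up comes back to the route at 16. This fallback makes no compound outside the list (F0).

Step 5.
- What may go wrong: Michael addition of the dienolate to unreacted or product enone (oligomerisation), proton exchange with the product followed by double alkylation, or acylation by the ester.
- Fallback: set out from 8 and alkylate the lithium enolate of N-methoxy-N-methylacetamide (LiN(i-Pr)2, THF, −78 °C) to give methyl 2-{2-[(3E)-7-[methoxy(methyl)amino]-4-methyl-7-oxohept-3-en-1-yl]-1,3-dioxolan-2-yl}acetate F1. Weinreb ketone synthesis with isopropenylmagnesium bromide (THF, −20 °C) then acylates at the amide in preference to the hindered ester and comes back at 11.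

Step 7.
- What may go wrong: over-reduction to the primary alcohol if the aluminium hemiacetal collapses before quenching, or hydrolysis of the enol silane during work-up.
- Fallback: set out from 12 and reduce the ester fully with LiAlH4 (Et2O, 0 °C, tartrate work-up) to 2-{2-[(3E)-4,8-dimethyl-7-(triethylsilyloxy)nona-3,7-dien-1-yl]-1,3-dioxolan-2-yl}ethan-1-ol F2. Oxidation with Dess–Martin periodinane buffered with NaHCO3 (CH2Cl2, 0 °C) then comes back at 13.

Step 11.
- What may go wrong: incomplete site selection between the two carbonyl groups (double methylenation), or enolisation of the C1 ketone toward C11 by the basic ylide, which stalls the reaction.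
- Fallback: set out from 16 and remove the competing carbonyl before C1 is unmasked. NaBH4 (MeOH, 0 °C) gives (12E)-8,8,12-trimethyl-1,4-dioxaspiro[4.10]pentadec-12-ene-7,9-diol F3 as a diastereomer mixture. Aqueous acid as in step 10 gives (2E,8E)-5-hydroxy-4,4,8-trimethylcycloundeca-2,8-dien-1-one F4. Excess Ph3P=CH2 gives racemic (3E,8E)-2,2,9-trimethyl-5-methylidenecycloundeca-3,8-dien-1-ol F5. Dess–Martin oxidation of F5 comes back at 19, from where step 12 sets the configuration as planned.

Step 12.
- What may go wrong: sluggish reduction of the hindered ketone at the low temperature needed to protect the diene, and poor facial selectivity if the flexible ring lets the C6 side compete as the large group.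
- Fallback: set out from 19 and use a stoichiometric chiral transfer reagent without free B–H bonds. (+)-B-Chlorodiisopinocampheylborane (THF, rt, diethanolamine work-up) reduces tert-alkyl ketones through a six-membered transition state with the quaternary side as the large group and cannot hydroborate the diene; it comes back at 20. This fallback makes no compound outside the list (F0).

## Further compounds

F0 | step 9 | none | none
F1 | step 5 | methyl 2-{2-[(3E)-7-[methoxy(methyl)amino]-4-methyl-7-oxohept-3-en-1-yl]-1,3-dioxolan-2-yl}acetate | COC(=O)CC1(OCCO1)CC/C=C(\C)CCC(=O)N(C)OC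
F2 | step 7 | 2-{2-[(3E)-4,8-dimethyl-7-(triethylsilyloxy)nona-3,7-dien-1-yl]-1,3-dioxolan-2-yl}ethan-1-ol | OCCC1(OCCO1)CC/C=C(\C)CCC(O[Si](CC)(CC)CC)=C(C)C
F3 | step 11 | (12E)-8,8,12-trimethyl-1,4-dioxaspiro[4.10]pentadec-12-ene-7,9-diol (diastereomer mixture) | OC1CC2(OCCO2)CC/C=C(\C)CCC(O)C1(C)C
F4 | step 11 | (2E,8E)-5-hydroxy-4,4,8-trimethylcycloundeca-2,8-dien-1-one (racemic) | O=C1/C=C/C(C)(C)C(O)CC/C(C)=C/CC1
F5 | step 11 | (3E,8E)-2,2,9-trimethyl-5-methylidenecycloundeca-3,8-dien-1-ol (racemic) | C=C1/C=C/C(C)(C)C(O)CC/C(C)=C/CC1
F0 | step 12 | none | none
A1 | alternative 1 | (4R,7E)-3,3,7-trimethyl-11-(trifluoromethanesulfonyloxy)dodeca-1,7,11-trien-4-yl 4-(tert-butyldimethylsilyloxy)-3-methoxybenzoate | C=CC(C)(C)[C@H](OC(=O)c1ccc(O[Si](C)(C)C(C)(C)C)c(OC)c1)CC/C(C)=C/CCC(=C)OS(=O)(=O)C(F)(F)F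
A2 | alternative 1 | (1R,3E,8E)-2,2,9-trimethyl-5-methylidenecycloundeca-3,8-dien-1-yl 4-(tert-butyldimethylsilyloxy)-3-methoxybenzoate | C=C1/C=C/C(C)(C)[C@H](OC(=O)c2ccc(O[Si](C)(C)C(C)(C)C)c(OC)c2)CC/C(C)=C/CC1
A3 | alternative 2 | 1-[(3E,8E)-9-iodo-2-methyl-5-methylidenedeca-3,8-dien-2-yl]cyclopropan-1-ol | OC1(CC1)C(C)(C)/C=C/C(=C)CC/C=C(\C)I
A4 | alternative 2 | (3E,8E)-2,2,9-trimethyl-5-methylidenecycloundeca-3,8-dien-1-one | C=C1/C=C/C(C)(C)C(=O)CC/C(C)=C/CC1
A5 | alternative 3 | {[(2E,6R,8E)-1,11-dibromo-3,7,7-trimethyl-10-methylideneundeca-2,8-dien-6-yl]oxy}(tert-butyl)dimethylsilane | BrC/C=C(\C)CC[C@@H](O[Si](C)(C)C(C)(C)C)C(C)(C)/C=C/C(=C)CBr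
A6 | alternative 3 | tert-butyldimethyl{[(1R,3E,8E)-2,2,9-trimethyl-5-methylidenecycloundeca-3,8-dien-1-yl]oxy}silane | C=C1/C=C/C(C)(C)[C@H](O[Si](C)(C)C(C)(C)C)CC/C(C)=C/CC1
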